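**Retrosynthetic overview** (C1–C15 are germacrane labels: O6 is the lactone oxygen, O8 carries the ester, C10 and C4 carry the CH2OH groups)
1. C7–C8 is cut last: a SmI2 ketyl radical from the C8 aldehyde closes the ten-membered ring onto C7 of a 3-(acetoxymethyl)butenolide; loss of acetate creates the exocyclic methylene and O8 is acylated in the same flask.
2. Ring order: the five-membered butenolide first (metathesis of a 2-(acetoxymethyl)acrylate ester), the ten-membered carbocycle second (radical step).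
3. C6: catalytic asymmetric Cr-mediated addition of a (Z)-iodoalkene to crotonaldehyde.
4. C4=C5 geometry: Cu-catalysed anti-carbomagnesiation of propargyl alcohol by the C8–C10/C1–C3 Grignard reagent, then I2.
5. C10: organocatalytic α-allylation of 4,4-dimethoxybutanal, itself made from acrolein dimethyl acetal and CO/H2.

Assumption: apart from the Kishi ligand, whose enantiomer is chosen in each coupling to deliver 16, each chiral catalyst or ligand is named in the enantiomeric form expected from its published facial model to give the drawn product; if a sense proves reversed, its mirror image is used.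

**Step 1**
Reactants: 1 3,3-dimethoxyprop-1-ene (acrolein dimethyl acetal)
Product: 2 4,4-dimethoxybutanal
Conditions: Rh(acac)(CO)2 (0.5 mol%), BiPhePhos (1 mol%), CO/H2 (1:1, 10 bar), toluene, 60 °C
Reagents that add atoms: carbon monoxide, [C-]#[O+]
Why: Linear-selective Rh-catalysed hydroformylation (the bulky bisphosphite puts the formyl group on the terminal carbon) gives the C14–C10–C9–C8 unit with C8 already masked; no stereocentre is formed.

**Step 2**
Reactants: 2 4,4-dimethoxybutanal; 3 allyltrimethylsilane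
Product: 5 (R)-2-(2,2-dimethoxyethyl)pent-4-en-1-ol, via (R)-2-allyl-4,4-dimethoxybutanal 4 (not isolated)
Conditions: (2R,5R)-5-benzyl-2-tert-butyl-3-methylimidazolidin-4-one·TFA (20 mol%), (NH4)2Ce(NO3)6 (2 equiv), NaHCO3, H2O (2 equiv), DME, −20 °C; then NaBH4, MeOH, −20 → 0 °C
Reagents that add atoms: none
Why: Organocatalytic SOMO α-allylation: the enamine radical cation formed by one-electron oxidation with tetravalent cerium is trapped by the allylsilane on the face opposite the benzyl and tert-butyl groups, setting C10 as R, and immediate NaBH4 reduction stops epimerisation of 4.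

**Step 3**
Reactants: 5 (R)-2-(2,2-dimethoxyethyl)pent-4-en-1-ol
Product: 6 (R)-tert-butyl{[2-(2,2-dimethoxyethyl)pent-4-en-1-yl]oxy}diphenylsilane
Conditions: TBDPSCl, imidazole, DMF, 0 °C → rt
Reagents that add atoms: tert-butyl(chloro)diphenylsilane, CC(C)(C)[Si](Cl)(c1ccccc1)c1ccccc1
Why: Standard silylation of a primary alcohol; the TBDPS ether survives Grignard formation, the Lewis acids used later and the acetal hydrolysis.

**Step 4**
Reactants: 6 (R)-tert-butyl{[2-(2,2-dimethoxyethyl)pent-4-en-1-yl]oxy}diphenylsilane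
Product: 8 (R)-{[5-bromo-2-(2,2-dimethoxyethyl)pentyl]oxy}(tert-butyl)diphenylsilane, via alkylzirconocene chloride 7 (not isolated)
Conditions: Cp2Zr(H)Cl (1.3 equiv), THF, rt; then NBS, 0 °C
Reagents that add atoms: N-bromosuccinimide, O=C1CCC(=O)N1Br
Why: Schwartz hydrozirconation places Zr on the terminal carbon of the monosubstituted alkene and electrophilic bromination of the C–Zr bond gives the primary bromide (C3) without touching acetal or silyl ether.

**Step 5**
Reactants: 8 (R)-{[5-bromo-2-(2,2-dimethoxyethyl)pentyl]oxy}(tert-butyl)diphenylsilane; 9 prop-2-yn-1-ol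
Product: 13 (2Z,6R)-6-[(tert-butyldiphenylsilyloxy)methyl]-2-(iodomethylidene)-8,8-dimethoxyoctan-1-ol, via chloromagnesium prop-2-yn-1-olate 10 (not isolated), via Grignard reagent 11 (not isolated), via alkenylmagnesium adduct 12 (not isolated)
Conditions: 8, Mg, THF, 40 °C; separately 9, i-PrMgCl (1.0 equiv), THF, −20 °C; combine, CuI (10 mol%), THF/Et2O, −10 °C → rt, 16 h; then I2, −40 → 0 °C
Reagents that add atoms: iodine, II
Why: Cu-catalysed anti-carbomagnesiation of the propargyl alkoxide (Duboudin–Jousseaume reaction) delivers the alkyl group to the internal alkyne carbon through a five-membered magnesium chelate, so iodinolysis gives only the iodoalkene with I cis to CH2OH, which is the C4=C5 geometry of the target.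

**Step 6**
Reactants: 13 (2Z,6R)-6-[(tert-butyldiphenylsilyloxy)methyl]-2-(iodomethylidene)-8,8-dimethoxyoctan-1-ol
Product: 14 (1Z,6R)-1-iodo-8,8-dimethoxy-2,6-bis[(tert-butyldiphenylsilyloxy)methyl]oct-1-ene
Conditions: TBDPSCl, imidazole, CH2Cl2, rt
Reagents that add atoms: tert-butyl(chloro)diphenylsilane, CC(C)(C)[Si](Cl)(c1ccccc1)c1ccccc1
Why: Silylation of the allylic primary alcohol (C15) so that only the C6 hydroxyl is free for the later esterification.

**Step 7**
Reactants: 14 (1Z,6R)-1-iodo-8,8-dimethoxy-2,6-bis[(tert-butyldiphenylsilyloxy)methyl]oct-1-ene; 15 (E)-but-2-enal (crotonaldehyde)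
Product: 16 (2E,4S,5Z,10R)-12,12-dimethoxy-6,10-bis[(tert-butyldiphenylsilyloxy)methyl]dodeca-2,5-dien-4-ol
Conditions: CrCl2 (10 mol%), valinol-derived oxazoline–sulfonamide ligand of Kishi (12 mol%, of the enantiomeric series that gives 4S), NiCl2(2,9-dimethyl-1,10-phenanthroline) (2 mol%), Mn powder, Cp2ZrCl2, LiCl, MeCN, rt
Reagents that add atoms: none
Why: Catalytic asymmetric Nozaki–Hiyama–Kishi coupling: the alkenylchromium adds 1,2 to the enal with retention of alkene geometry and the chiral ligand on chromium selects the aldehyde face, giving the 4S carbinol (C6 of the target) independently of the remote C10 centre.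

**Step 8**
Reactants: 17 2-(bromomethyl)acrylic acid
Product: 18 2-(acetoxymethyl)acrylic acid
Conditions: NaOAc (3 equiv), AcOH, 50 °C
Reagents that add atoms: sodium acetate, CC(=O)[O-].[Na+]
Why: Allylic substitution of bromide by acetate in acetic acid, where the acrylic acid stays protonated and cannot alkylate itself, installs the acyloxy leaving group needed in the radical step.

**Step 9**
Reactants: 16 (2E,4S,5Z,10R)-12,12-dimethoxy-6,10-bis[(tert-butyldiphenylsilyloxy)methyl]dodeca-2,5-dien-4-ol; 18 2-(acetoxymethyl)acrylic acid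
Product: 19 (2E,4S,5Z,10R)-12,12-dimethoxy-6,10-bis[(tert-butyldiphenylsilyloxy)methyl]dodeca-2,5-dien-4-yl 2-(acetoxymethyl)acrylate
Conditions: DIC, DMAP (10 mol%), CH2Cl2, −20 → 0 °C
Reagents that add atoms: none
Why: Steglich esterification acylates the secondary bis-allylic alcohol under neutral conditions without ionising it, so C6 is untouched.

**Step 10**
Reactants: 19 (2E,4S,5Z,10R)-12,12-dimethoxy-6,10-bis[(tert-butyldiphenylsilyloxy)methyl]dodeca-2,5-dien-4-yl 2-(acetoxymethyl)acrylate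
Product: 20 (5R)-3-(acetoxymethyl)-5-[(1Z,6R)-8,8-dimethoxy-2,6-bis[(tert-butyldiphenylsilyloxy)methyl]oct-1-en-1-yl]furan-2(5H)-one
Conditions: second-generation Hoveyda–Grubbs catalyst (5 mol%), 1,4-benzoquinone (10 mol%), toluene (0.005 M), 80 °C
Reagents that add atoms: none
Why: Ring-closing metathesis between the acrylate and the propenyl group closes the five-membered butenolide with loss of propene, while the hindered trisubstituted C4=C5 alkene does not take part.

**Step 11**
Reactants: 20 (5R)-3-(acetoxymethyl)-5-[(1Z,6R)-8,8-dimethoxy-2,6-bis[(tert-butyldiphenylsilyloxy)methyl]oct-1-en-1-yl]furan-2(5H)-one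
Product: 21 (3R,7Z)-8-[(2R)-4-(acetoxymethyl)-5-oxo-2,5-dihydrofuran-2-yl]-3,7-bis[(tert-butyldiphenylsilyloxy)methyl]oct-7-enal
Conditions: LiBF4, MeCN/H2O (50:1), rt
Reagents that add atoms: water, O
Why: Mild Lewis-acid hydrolysis of the dimethyl acetal frees the C8 aldehyde while the TBDPS ethers, the allylic acetate and the butenolide are left intact.

**Step 12**
Reactants: 21 (3R,7Z)-8-[(2R)-4-(acetoxymethyl)-5-oxo-2,5-dihydrofuran-2-yl]-3,7-bis[(tert-butyldiphenylsilyloxy)methyl]oct-7-enal; 22 methacryloyl chloride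
Product: 24 [(3aR,4S,6R,10Z,11aR)-6,10-bis[(tert-butyldiphenylsilyloxy)methyl]-3-methylidene-2-oxo-3a,4,5,6,7,8,9,11a-octahydrocyclodeca[b]furan-4-yl] 2-methylprop-2-enoate, via diiodosamarium alkoxide 23 (not isolated)
Conditions: SmI2 (2.3 equiv), HMPA (8 equiv), THF, −78 °C, 21 added over 6 h (final 0.002 M); then 22 (4 equiv), DMAP (0.2 equiv), −78 → 0 °C
Reagents that add atoms: none
Why: Proposed new method: SmI2 reduces the aldehyde to a samarium ketyl radical that adds 10-exo to the electron-poor C7 of the butenolide on the face anti to the C6 side chain (trans lactone, 7R), with C9 anti to C11 and the bulky samarium-bound oxygen in the open position next to H-7 where it can chelate the lactone carbonyl (8S); a second SmI2 reduces the α-lactone radical to the samarium enolate, which expels acetate (E1cB) to form the exocyclic methylene, and the trivalent samarium alkoxide is acylated in the flask before it can translactonise; the closest known reactions are SmI2 ketyl–olefin cyclisations onto acrylates and butenolides (rings up to eight-membered) and SmI2 reductive eliminations of β-acyloxy esters.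

**Step 13**
Reactants: 24 [(3aR,4S,6R,10Z,11aR)-6,10-bis[(tert-butyldiphenylsilyloxy)methyl]-3-methylidene-2-oxo-3a,4,5,6,7,8,9,11a-octahydrocyclodeca[b]furan-4-yl] 2-methylprop-2-enoate
Product: 25 [(3aR,4S,6R,10Z,11aR)-6,10-bis(hydroxymethyl)-3-methylidene-2-oxo-3a,4,5,6,7,8,9,11a-octahydrocyclodeca[b]furan-4-yl] 2-methylprop-2-enoate
Conditions: HF·pyridine, pyridine, THF, 0 °C → rt
Reagents that add atoms: none
Why: Buffered fluoride desilylation removes both primary TBDPS ethers without Michael addition to the α-methylene lactone or the methacrylate and without acyl migration.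

**Compound list**
1 | 3,3-dimethoxyprop-1-ene | C=CC(OC)OC | starting material
2 | 4,4-dimethoxybutanal | O=CCCC(OC)OC | intermediate
3 | allyltrimethylsilane | C=CC[Si](C)(C)C | starting material
4 | (R)-2-allyl-4,4-dimethoxybutanal | COC(OC)C[C@H](C=O)CC=C | intermediate
5 | (R)-2-(2,2-dimethoxyethyl)pent-4-en-1-ol | COC(OC)C[C@H](CO)CC=C | intermediate
6 | (R)-tert-butyl{[2-(2,2-dimethoxyethyl)pent-4-en-1-yl]oxy}diphenylsilane | COC(OC)C[C@H](CO[Si](c1ccccc1)(c1ccccc1)C(C)(C)C)CC=C | intermediate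
7 | chloro-bis(cyclopentadienyl)[(4R)-4-[(tert-butyldiphenylsilyloxy)methyl]-6,6-dimethoxyhexyl]zirconium | COC(OC)C[C@H](CO[Si](c1ccccc1)(c1ccccc1)C(C)(C)C)CCC[Zr](Cl)(C1C=CC=C1)C1C=CC=C1 | intermediate
8 | (R)-{[5-bromo-2-(2,2-dimethoxyethyl)pentyl]oxy}(tert-butyl)diphenylsilane | COC(OC)C[C@H](CO[Si](c1ccccc1)(c1ccccc1)C(C)(C)C)CCCBr | intermediate
9 | prop-2-yn-1-ol | C#CCO | starting material
10 | chloromagnesium prop-2-yn-1-olate | C#CCO[Mg]Cl | intermediate
11 | [(4R)-4-[(tert-butyldiphenylsilyloxy)methyl]-6,6-dimethoxyhexyl]magnesium bromide | COC(OC)C[C@H](CO[Si](c1ccccc1)(c1ccccc1)C(C)(C)C)CCC[Mg]Br | intermediate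
12 | (Z)-alkenylmagnesium bromide adduct, Mg cis to the CH2OMgCl group | COC(OC)C[C@H](CO[Si](c1ccccc1)(c1ccccc1)C(C)(C)C)CCC/C(CO[Mg]Cl)=C/[Mg]Br | intermediate
13 | (2Z,6R)-6-[(tert-butyldiphenylsilyloxy)methyl]-2-(iodomethylidene)-8,8-dimethoxyoctan-1-ol | COC(OC)C[C@H](CO[Si](c1ccccc1)(c1ccccc1)C(C)(C)C)CCC/C(CO)=C/I | intermediate
14 | (1Z,6R)-1-iodo-8,8-dimethoxy-2,6-bis[(tert-butyldiphenylsilyloxy)methyl]oct-1-ene | COC(OC)C[C@H](CO[Si](c1ccccc1)(c1ccccc1)C(C)(C)C)CCC/C(CO[Si](c1ccccc1)(c1ccccc1)C(C)(C)C)=C/I | intermediate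
15 | (E)-but-2-enal | C/C=C/C=O | starting material
16 | (2E,4S,5Z,10R)-12,12-dimethoxy-6,10-bis[(tert-butyldiphenylsilyloxy)methyl]dodeca-2,5-dien-4-ol | COC(OC)C[C@H](CO[Si](c1ccccc1)(c1ccccc1)C(C)(C)C)CCC/C(CO[Si](c1ccccc1)(c1ccccc1)C(C)(C)C)=C/[C@H](/C=C/C)O | intermediate
17 | 2-(bromomethyl)acrylic acid | C=C(CBr)C(=O)O | starting material
18 | 2-(acetoxymethyl)acrylic acid | C=C(COC(C)=O)C(=O)O | intermediate
19 | (2E,4S,5Z,10R)-12,12-dimethoxy-6,10-bis[(tert-butyldiphenylsilyloxy)methyl]dodeca-2,5-dien-4-yl 2-(acetoxymethyl)acrylate | COC(OC)C[C@H](CO[Si](c1ccccc1)(c1ccccc1)C(C)(C)C)CCC/C(CO[Si](c1ccccc1)(c1ccccc1)C(C)(C)C)=C/[C@H](/C=C/C)OC(=O)C(=C)COC(C)=O | intermediate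
20 | (5R)-3-(acetoxymethyl)-5-[(1Z,6R)-8,8-dimethoxy-2,6-bis[(tert-butyldiphenylsilyloxy)methyl]oct-1-en-1-yl]furan-2(5H)-one | COC(OC)C[C@H](CO[Si](c1ccccc1)(c1ccccc1)C(C)(C)C)CCC/C(CO[Si](c1ccccc1)(c1ccccc1)C(C)(C)C)=C/[C@H]1OC(=O)C(COC(C)=O)=C1 | intermediate
21 | (3R,7Z)-8-[(2R)-4-(acetoxymethyl)-5-oxo-2,5-dihydrofuran-2-yl]-3,7-bis[(tert-butyldiphenylsilyloxy)methyl]oct-7-enal | O=CC[C@H](CO[Si](c1ccccc1)(c1ccccc1)C(C)(C)C)CCC/C(CO[Si](c1ccccc1)(c1ccccc1)C(C)(C)C)=C/[C@H]1OC(=O)C(COC(C)=O)=C1 | intermediate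
22 | methacryloyl chloride | C=C(C)C(Cl)=O | starting material
23 | diiodosamarium alkoxide of the 8-hydroxy ten-membered α-methylene lactone (6R,7R,8S,10R) | I[Sm](I)O[C@H]1C[C@H](CO[Si](c3ccccc3)(c3ccccc3)C(C)(C)C)CCC/C(CO[Si](c3ccccc3)(c3ccccc3)C(C)(C)C)=C/[C@H]2OC(=O)C(=C)[C@H]12 | intermediate
24 | [(3aR,4S,6R,10Z,11aR)-6,10-bis[(tert-butyldiphenylsilyloxy)methyl]-3-methylidene-2-oxo-3a,4,5,6,7,8,9,11a-octahydrocyclodeca[b]furan-4-yl] 2-methylprop-2-enoate | C=C(C)C(=O)O[C@H]1C[C@H](CO[Si](c3ccccc3)(c3ccccc3)C(C)(C)C)CCC/C(CO[Si](c3ccccc3)(c3ccccc3)C(C)(C)C)=C/[C@H]2OC(=O)C(=C)[C@H]12 | intermediate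
25 | [(3aR,4S,6R,10Z,11aR)-6,10-bis(hydroxymethyl)-3-methylidene-2-oxo-3a,4,5,6,7,8,9,11a-octahydrocyclodeca[b]furan-4-yl] 2-methylprop-2-enoate | C=C(C)C(=O)O[C@H]1C[C@H](CO)CCC/C(CO)=C/[C@H]2OC(=O)C(=C)[C@H]12 | target

**Totals**
Total step count: 13. Longest linear sequence: 12 (steps 1–7 and 9–13; step 8 is a one-step branch).

**Steps most likely to fail, with fallbacks**

Step 12 (ketyl closure of the ten-membered ring). Likely failures are slow medium-ring closure with pinacol dimer or simple reduction, or the C8 epimer. The fallback closes the same C7–C8 bond from an allylic bromide with CrCl2. It sets out from 16. Esterification with 17 (DIC, DMAP) gives the 2-(bromomethyl)acrylate ester F1. The same metathesis as in step 10 gives the 3-(bromomethyl)butenolide F2. LiBF4 hydrolysis gives the bromo aldehyde F3. CrCl2 (6 equiv), THF/DMF, rt, slow addition (0.002 M) gives the 8-hydroxy ten-membered lactone F4: the ring-locked E-allylchromium reacts through a closed chair transition state (7,8-anti, hence 8S) on the face anti to the C6 side chain. Acylation of F4 with 22 (Et3N, DMAP, CH2Cl2) comes back to the route at 24.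

Step 7 (asymmetric Cr coupling). Likely failures are modest enantioselectivity or poor turnover with the hindered Z-iodide; the C6 epimer would be hard to separate before the ring is closed. The fallback sets C6 by ketone reduction instead of C–C addition. It sets out from 14. Carbonylative Sonogashira coupling with propyne and CO (PdCl2(PPh3)2, CuI, Et3N, THF, 1 atm) gives the cross-conjugated ynone F5. Asymmetric transfer hydrogenation with RuCl[(R,R)-TsDPEN](p-cymene), HCO2H/Et3N gives the (4R)-propargylic alcohol F6. Trans-reduction of the alkyne with NaAlH2(OCH2CH2OMe)2 (THF, 0 °C) gives the E-propenyl carbinol and comes back to the route at 16.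

Step 5 (carbomagnesiation with a valuable functionalised Grignard reagent). Likely failures are competing deprotonation of the alkyne C–H and low conversion. The fallback builds the same trisubstituted alkene by syn-carbocupration of an ynoate. It sets out from 8 through Grignard reagent 11 and bypasses 13 and 14. Methyl 4-hydroxybut-2-ynoate is silylated (TBDPSCl, imidazole) to methyl 4-[(tert-butyldiphenylsilyl)oxy]but-2-ynoate F7. Reagent 11 with CuBr·SMe2 (THF, −78 °C) gives the alkylcopper reagent F8. F8 adds syn across F7 at −78 °C to give the alkenylcopper adduct F9, and a MeOH quench at −78 °C gives the (Z)-enoate F10 with CH2OSi cis to the ester. i-Bu2AlH (CH2Cl2, −78 °C) gives the allylic alcohol F11 and MnO2 gives the (Z)-enal F12. The asymmetric Cr coupling of step 7, now between F12 and (E)-1-iodoprop-1-ene with the appropriate enantiomer of the valinol-derived ligand, comes back to the route at 16.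

**Further compounds**
F1 | step 12 | (2E,4S,5Z,10R)-12,12-dimethoxy-6,10-bis[(tert-butyldiphenylsilyloxy)methyl]dodeca-2,5-dien-4-yl 2-(bromomethyl)acrylate | COC(OC)C[C@H](CO[Si](c1ccccc1)(c1ccccc1)C(C)(C)C)CCC/C(CO[Si](c1ccccc1)(c1ccccc1)C(C)(C)C)=C/[C@H](/C=C/C)OC(=O)C(=C)CBr
F2 | step 12 | (5R)-3-(bromomethyl)-5-[(1Z,6R)-8,8-dimethoxy-2,6-bis[(tert-butyldiphenylsilyloxy)methyl]oct-1-en-1-yl]furan-2(5H)-one | COC(OC)C[C@H](CO[Si](c1ccccc1)(c1ccccc1)C(C)(C)C)CCC/C(CO[Si](c1ccccc1)(c1ccccc1)C(C)(C)C)=C/[C@H]1OC(=O)C(CBr)=C1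
F3 | step 12 | (3R,7Z)-8-[(2R)-4-(bromomethyl)-5-oxo-2,5-dihydrofuran-2-yl]-3,7-bis[(tert-butyldiphenylsilyloxy)methyl]oct-7-enal | O=CC[C@H](CO[Si](c1ccccc1)(c1ccccc1)C(C)(C)C)CCC/C(CO[Si](c1ccccc1)(c1ccccc1)C(C)(C)C)=C/[C@H]1OC(=O)C(CBr)=C1
F4 | step 12 | (3aR,4S,6R,10Z,11aR)-4-hydroxy-6,10-bis[(tert-butyldiphenylsilyloxy)methyl]-3-methylidene-3a,4,5,6,7,8,9,11a-octahydrocyclodeca[b]furan-2(3H)-one | O[C@H]1C[C@H](CO[Si](c3ccccc3)(c3ccccc3)C(C)(C)C)CCC/C(CO[Si](c3ccccc3)(c3ccccc3)C(C)(C)C)=C/[C@H]2OC(=O)C(=C)[C@H]12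
F5 | step 7 | (5Z,10R)-12,12-dimethoxy-6,10-bis[(tert-butyldiphenylsilyloxy)methyl]dodec-5-en-2-yn-4-one | COC(OC)C[C@H](CO[Si](c1ccccc1)(c1ccccc1)C(C)(C)C)CCC/C(CO[Si](c1ccccc1)(c1ccccc1)C(C)(C)C)=C/C(=O)C#CC
F6 | step 7 | (4R,5Z,10R)-12,12-dimethoxy-6,10-bis[(tert-butyldiphenylsilyloxy)methyl]dodec-5-en-2-yn-4-ol | COC(OC)C[C@H](CO[Si](c1ccccc1)(c1ccccc1)C(C)(C)C)CCC/C(CO[Si](c1ccccc1)(c1ccccc1)C(C)(C)C)=C/[C@H](C#CC)O
F7 | step 5 | methyl 4-[(tert-butyldiphenylsilyl)oxy]but-2-ynoate | COC(=O)C#CCO[Si](c1ccccc1)(c1ccccc1)C(C)(C)C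
F8 | step 5 | [(4R)-4-[(tert-butyldiphenylsilyloxy)methyl]-6,6-dimethoxyhexyl]copper | COC(OC)C[C@H](CO[Si](c1ccccc1)(c1ccccc1)C(C)(C)C)CCC[Cu]
F9 | step 5 | methyl (7R)-2-cuprio-9,9-dimethoxy-3,7-bis[(tert-butyldiphenylsilyloxy)methyl]non-2-enoate, copper cis to the new alkyl chain | COC(OC)C[C@H](CO[Si](c1ccccc1)(c1ccccc1)C(C)(C)C)CCC/C(CO[Si](c1ccccc1)(c1ccccc1)C(C)(C)C)=C(/C(=O)OC)[Cu]
F10 | step 5 | methyl (2Z,7R)-9,9-dimethoxy-3,7-bis[(tert-butyldiphenylsilyloxy)methyl]non-2-enoate | COC(OC)C[C@H](CO[Si](c1ccccc1)(c1ccccc1)C(C)(C)C)CCC/C(CO[Si](c1ccccc1)(c1ccccc1)C(C)(C)C)=C/C(=O)OC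
F11 | step 5 | (2Z,7R)-9,9-dimethoxy-3,7-bis[(tert-butyldiphenylsilyloxy)methyl]non-2-en-1-ol | COC(OC)C[C@H](CO[Si](c1ccccc1)(c1ccccc1)C(C)(C)C)CCC/C(CO[Si](c1ccccc1)(c1ccccc1)C(C)(C)C)=C/CO
F12 | step 5 | (2Z,7R)-9,9-dimethoxy-3,7-bis[(tert-butyldiphenylsilyloxy)methyl]non-2-enal | COC(OC)C[C@H](CO[Si](c1ccccc1)(c1ccccc1)C(C)(C)C)CCC/C(CO[Si](c1ccccc1)(c1ccccc1)C(C)(C)C)=C/C=O
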